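The readings come from a simulation with made-up constants.

Larch is the flask asked about, followed so far; maple is the earlier run with less reagent in the second phase.

all flasks: starting material 0.036 M

| flask | reagent in the second phase | remark | time | volume of the second phase over the first |
|---|---|---|---|---|
| larch | 0.054 M | the very flask that is asked about, followed so far |  |  |
| maple | 0.036 M | run made earlier |  |  |
| flask | 0.0540 M |  | 1.5 h | 0.50 |

- larch (time / min: target / %, starting material / %): 2.00: 0.8, 100.3; 3.00: 1.7, 98.6; 5.00: 4.2, 95.6; 8.00: 7.3, 92.0; 12.0: 14.1, 85.0; 20.0: 24.4, 71.6; 25.0: 28.8, 65.0
- maple (time / min: target / %, starting material / %): 8.00: 5.2, 93.9; 12.0: 9.9, 90.4; 15.0: 12.5, 85.4; 25.0: 20.6, 74.7; 40.0: 28.6, 62.2; 60.0: 34.8, 49.5; 90.0: 37.6, 38.9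

(readings scatter by 0.5 percentage points)

- in the second phase: reagent in the second phase; everything else is in the first
- charges count per volume of the first phase; a concentration in a rate is the amount of a species over the volume of its own phase; every rate counts per litre of the first phase
- the earlier runs were read with a standard deviation of 0.5 percentage points
- the earlier runs hold the two phases in the same ratio of volumes as the flask asked about

- north: doubling the transfer coefficient of the reagent in the second phase, all else as stated
- south-west: doubling the amount of reagent in the second phase, all else as stated

- target at 1.5 h, in percent of the starting material charged
- the change that raises the amount of target at 1.5 h, in percent of the starting material charged most ("none" if none brings more than 2 percentage points) (north / south-west / none)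
- amount of target at 1.5 h, in percent of the starting material charged, after south-west

Divide the target by the starting material consumed. At 25.0 min larch gives 82.3% and maple 81.4%, close within the scatter although their reagent charges stand at 1.50 to one, so read this number by the clock. Maple at 90.0 min, the asked time, gives 61.5%: call it the kept share, the part of the consumed starting material standing as target at that time.

For the consumption, treat the starting material as pseudo-first-order: the logarithms of the fractions left at 25.0 min stand at 1.48 to one, near the charge ratio. Raise maple's fraction left to the charge ratio: I estimate that larch holds 24.3% starting material at 1.5 h, so my reckoning gives 46.6% target. On the same reckoning, doubled reagent leaves 5.89% and gives 57.9%. But one number is not enough here: with less starting material left at that time, target forms earlier and ages longer, so take that figure as high. The two runs differ in the reagent charge, and the consumption follows it, so south-west is the change they measure; choose south-west.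

The forecast gives 36%, none and 10%, on the ground that “The target tracks starting material identically in both runs”; it reads target off the starting material left, mine off the clock.

The flask gives 46.6%; the best change is south-west, gaining 3.5 percentage points against 0.73 points for north, and reaching 50.2%.

    reagent in the reaction phase ⇌ reagent in the second phase, rate k1*([reagent in the reaction phase] - [reagent in the second phase]/K1) per volume of the first phase (partition coefficient = 2.30, kL = 0.0630 min⁻¹)
    starting material + reagent in the reaction phase → target (k = 1.40 L mol⁻¹ min⁻¹)
    target ⇌ isomer of the product (K = 0.740, k = 0.0190 min⁻¹)
    reagent in the reaction phase + target → over-reaction product (k = 0.110 L mol⁻¹ min⁻¹)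
    reagent in the reaction phase → decomposed reagent (k = 0.00260 min⁻¹)

The kept share of the flask is 59.9%, and that of a neighbour flask with 0.061 M starting material, holding 39.1% target and 36% starting material, is 61.1% at the same time. By their interconversion alone, both ways together, target and isomer of the product relax with a half-life of 0.259 h, short against 1.5 h, and at the asked time the forward step to the isomer alone uses target 19 times faster than the step to over-reaction product; the flask then holds 27.2% isomer of the product and 4.03% over-reaction product.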